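**Retrosynthetic overview**

1. Numbering runs from the ester carbonyl (C1) to the bromine-bearing carbon (C20); the only ring is the oxolane O/C5–C8 with trans arms (5R,8S). Cut back to C4 and C9, this ring is C2-symmetric (2S,5S)-2,5-bis(hydroxymethyl)oxolane, and both stereocentres are latent in achiral meso-1,2:5,6-diepoxyhexane (oxiranes C4–C5 and C8–C9).
2. The ring is closed first, in the key step: a chiral (salen)cobalt acetate hydrolyses one of the two enantiotopic oxiranes at C4, and the freed C5 hydroxyl opens the other at C8 (O–C8 bond, 5-exo).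
3. The meso diepoxide is made diastereomerically pure from meso-2,5-dibromoadipate (reduction, doubly inverting closure). Peracid epoxidation of hexa-1,5-diene is avoided because the matched chiral diepoxide in that mixture would be hydrolysed by the same catalyst and would cyclise to the cis diol.
4. The two homotopic arms are then differentiated: C3–C4 by Giese addition of the mono-iodide to methyl acrylate, C9≡C10 by aldehyde-to-alkyne homologation.
5. Side chain C11–C20: E-iodoalkene by hydrozirconation, Z-C17=C18 by Wittig reaction with (E)-3-bromoacrolein; the last bond C10–C11 is made by Sonogashira coupling.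

Key step: step 3

Remark: the (R,R) catalyst is taken to hydrolyse (S)-configured monoalkyl oxiranes, as in the resolution of simple 1,2-epoxyalkanes, and commercial diethyl meso-2,5-dibromoadipate is taken as diastereomerically pure (it can be recrystallised).

**Route**

Step 1
Reactants: 1 diethyl (2R,5S)-2,5-dibromohexanedioate (meso)
Product: 2 (2R,5S)-2,5-dibromohexane-1,6-diol (meso)
Conditions: i-Bu2AlH (5 equiv), CH2Cl2, −78 → 0 °C; aq. potassium sodium tartrate
Reagents that add atoms: none
Why: Ester reduction with an electrophilic aluminium hydride: at low temperature hydride transfer to the ester carbonyls is much faster than attack on the secondary C–Br bonds and no enolate is formed, so both bromine-bearing carbons should keep their configuration and the meso relation of 1 passes into bromohydrin 2.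

Step 2
Reactants: 2 (2R,5S)-2,5-dibromohexane-1,6-diol
Product: 3 meso-1,2:5,6-diepoxyhexane
Conditions: KOH (powdered, 3 equiv), Et2O, 0 °C → rt; filtration, distillation
Reagents that add atoms: none
Why: Twofold Williamson-type closure of a bromohydrin: each primary alkoxide displaces the neighbouring bromide from the back (3-exo-tet), and inversion at both carbons of a meso compound again gives a meso compound, so the diepoxide should form free of the chiral diastereomers.

Step 3
Reactants: 3 meso-1,2:5,6-diepoxyhexane
Product: 5 [(2S,5S)-tetrahydrofuran-2,5-diyl]dimethanol, via epoxy diol 4 (not isolated)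
Conditions: (R,R)-(salen)Co(OAc) (1 mol%, made from the divalent cobalt complex (R,R)-(salen)Co with AcOH and air), H2O (1.0 equiv), THF, 0 °C → rt; then CSA (5 mol%), CH2Cl2, rt
Reagents that add atoms: water, O
Why: One trivalent cobalt centre of (R,R)-N,N'-bis(3,5-di-tert-butylsalicylidene)-1,2-cyclohexanediaminocobalt acetate binds an oxirane as a Lewis acid while a second delivers hydroxide to its unsubstituted carbon C4, and this cooperative pathway should accept only the (S)-configured oxirane of 3, giving epoxy diol 4 with C5 untouched. The C5 hydroxyl of 4 then attacks the internal carbon C8 of the remaining (R)-oxirane from the back, assisted by the cobalt Lewis acid or by the trace of sulfonic acid, forming the O–C8 bond and closing the oxolane in the 5-exo-tet mode. The closest known reaction types are the hydrolytic kinetic resolution of terminal monoalkyl oxiranes by this catalyst and the 5-exo cyclisation of 4,5-epoxy alcohols. C5 is fixed by the catalyst's choice between the two enantiotopic oxiranes (retention), and C8 by the stereospecific inversion of the ring closure, so the meso relation becomes the trans (2S,5S) ring. The step needs enantiotopic-group selectivity, secured because each oxirane is an unhindered terminal monoalkyl oxirane and water is limited to one equivalent so the mismatched oxirane is not hydrolysed. It also needs 5-exo attack by the secondary hydroxyl to beat 6-exo attack by the primary one, secured by the shorter tether of the C5 hydroxyl to C8.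

Step 4
Reactants: 5 [(2S,5S)-tetrahydrofuran-2,5-diyl]dimethanol
Product: 6 [(2S,5S)-5-(iodomethyl)tetrahydrofuran-2-yl]methanol
Conditions: PPh3 (1.0 equiv), imidazole (1.5 equiv), I2 (1.0 equiv), THF–MeCN, 0 °C
Reagents that add atoms: iodine, II
Why: Appel-type iodination of a primary alcohol through an alkoxyphosphonium iodide: the two hydroxymethyl arms of the C2-symmetric diol are homotopic, so reaction at either gives the same mono-iodide, which one equivalent of reagent should deliver in a statistical mixture from which unreacted 5 is recovered for recycling, and no stereocentre is involved.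

Step 5
Reactants: 6 [(2S,5S)-5-(iodomethyl)tetrahydrofuran-2-yl]methanol; 7 methyl acrylate
Product: 8 methyl 4-[(2R,5S)-5-(hydroxymethyl)tetrahydrofuran-2-yl]butanoate
Conditions: 7 (8 equiv), Bu3SnH (1.3 equiv, slow addition), AIBN (0.1 equiv), PhH, 80 °C; aq. KF
Reagents that add atoms: none
Why: Giese reaction: iodine abstraction by the stannyl radical gives a nucleophilic primary alkyl radical at C4 that adds to the unsubstituted terminus of the electron-poor alkene faster than it is reduced when the stannane is kept dilute, the α-ester radical is then quenched by the stannane, and neither the free hydroxyl nor the ring stereocentres take part.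

Step 6
Reactants: 8 methyl 4-[(2R,5S)-5-(hydroxymethyl)tetrahydrofuran-2-yl]butanoate
Product: 9 methyl 4-[(2R,5S)-5-formyltetrahydrofuran-2-yl]butanoate
Conditions: Dess–Martin periodinane (1.3 equiv), NaHCO3, CH2Cl2, 0 °C → rt; used crude
Reagents that add atoms: none
Why: Dess–Martin oxidation of a primary alcohol stops at the aldehyde under buffered, nearly neutral conditions, so the α-alkoxy stereocentre C8 should not epimerise and the methyl ester is untouched.

Step 7
Reactants: 9 methyl 4-[(2R,5S)-5-formyltetrahydrofuran-2-yl]butanoate
Product: 10 methyl 4-[(2R,5S)-5-ethynyltetrahydrofuran-2-yl]butanoate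
Conditions: dimethyl (1-diazo-2-oxopropyl)phosphonate (1.3 equiv), K2CO3 (2 equiv), MeOH, 0 °C → rt
Reagents that add atoms: dimethyl (1-diazo-2-oxopropyl)phosphonate, COP(=O)(OC)C(=[N+]=[N-])C(C)=O
Why: Seyferth–Gilbert homologation in the Ohira–Bestmann variant: methoxide releases the diazomethylphosphonate anion, which converts the aldehyde through a diazoalkene and 1,2-hydrogen shift of the alkylidene carbene into the terminal alkyne C9≡C10, while the mild carbonate base at low temperature should leave C8 intact and methanol cannot change a methyl ester.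

Step 8
Reactants: 11 hept-6-yn-1-ol
Product: 12 7-iodohept-1-yne
Conditions: PPh3, imidazole, I2, CH2Cl2, 0 °C → rt
Reagents that add atoms: iodine, II
Why: Appel-type iodination of a primary alcohol, to which the terminal alkyne is inert.

Step 9
Reactants: 12 7-iodohept-1-yne
Product: 14 (1E)-1,7-diiodohept-1-ene, via alkenylzirconocene chloride 13 (not isolated)
Conditions: Cp2Zr(H)Cl (1.2 equiv), THF, rt, dark; then I2, 0 °C
Reagents that add atoms: iodine, II
Why: Hydrozirconation–iodinolysis: syn addition of Zr–H places zirconium on the terminal carbon and iodine replaces it with retention, so only the E iodoalkene (the future C11=C12) should form, and the primary alkyl iodide is not expected to be reduced by Cp2Zr(H)Cl in the dark at room temperature.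

Step 10
Reactants: 14 (1E)-1,7-diiodohept-1-ene
Product: 15 [(6E)-7-iodohept-6-en-1-yl]triphenylphosphonium iodide
Conditions: PPh3 (1.1 equiv), MeCN, 80 °C
Reagents that add atoms: triphenylphosphine, c1ccc(cc1)P(c1ccccc1)c1ccccc1
Why: SN2 quaternisation of the phosphine by the primary alkyl iodide, whereas the sp2 C–I bond does not react with a phosphine in the absence of a transition metal, so the E iodoalkene is carried through.

Step 11
Reactants: 16 3,3-diethoxyprop-1-yne
Product: 18 (1E)-1-bromo-3,3-diethoxyprop-1-ene, via alkenylzirconocene chloride 17 (not isolated)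
Conditions: Cp2Zr(H)Cl (1.2 equiv), THF, rt; then NBS, 0 °C
Reagents that add atoms: N-bromosuccinimide, O=C1CCC(=O)N1Br
Why: Hydrozirconation–bromination: syn addition of Zr–H to the terminal alkyne with zirconium at the terminal carbon and electrophilic cleavage of the C–Zr bond by NBS with retention should give the E bromoalkene (the future C19=C20) while the acetal is inert.

Step 12
Reactants: 18 (1E)-1-bromo-3,3-diethoxyprop-1-ene
Product: 19 (2E)-3-bromoprop-2-enal
Conditions: 1 M aq. HCl, pentane–Et2O, 0 °C → rt; water wash, MgSO4, used at once as a dried solution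
Reagents that add atoms: water, O
Why: Acid-catalysed acetal hydrolysis through the oxocarbenium ion, in which the more stable E geometry is not at risk, and the volatile, sensitive enal is taken on without concentration.

Step 13
Reactants: 15 [(6E)-7-iodohept-6-en-1-yl]triphenylphosphonium iodide; 19 (2E)-3-bromoprop-2-enal
Product: 21 (1E,3Z,9E)-1-bromo-10-iododeca-1,3,9-triene, via phosphorus ylide 20 (not isolated)
Conditions: NaN(SiMe3)2 (1.0 equiv), THF, −78 → 0 °C; then 19, −78 → 0 °C, dark
Reagents that add atoms: none
Why: Wittig reaction of a non-stabilised ylide under lithium-free conditions at low temperature: irreversible formation of the cis-oxaphosphetane should give the Z alkene C17=C18, 1,2-addition to the enal carbonyl should outpace attack at the bromine-bearing carbon, and both preformed E haloalkenes are untouched.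

Step 14
Reactants: 10 methyl 4-[(2R,5S)-5-ethynyltetrahydrofuran-2-yl]butanoate; 21 (1E,3Z,9E)-1-bromo-10-iododeca-1,3,9-triene
Product: 22 methyl 4-[(2R,5S)-5-[(3E,9Z,11E)-12-bromododeca-3,9,11-trien-1-yn-1-yl]tetrahydrofuran-2-yl]butanoate
Conditions: 21 (1.2 equiv), Pd(PPh3)4 (5 mol%), CuI (10 mol%), Et3N, THF, 0 °C → rt, degassed, dark
Reagents that add atoms: none
Why: Sonogashira coupling: zerovalent palladium inserts into the alkenyl C–I bond far faster than into the dienyl C–Br bond at or below room temperature, the copper acetylide of 10 transmetalates and reductive elimination forms C10–C11 with retention of the E geometry, the ester, the oxolane stereocentres and the bromodiene being spectators.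

**Compound list**

1 | diethyl (2R,5S)-2,5-dibromohexanedioate (meso) | CCOC(=O)[C@@H](Br)CC[C@@H](Br)C(=O)OCC | starting material
2 | (2R,5S)-2,5-dibromohexane-1,6-diol (meso) | OC[C@@H](Br)CC[C@@H](Br)CO | intermediate
3 | meso-1,2:5,6-diepoxyhexane, (2R)-2-[2-[(2S)-oxiran-2-yl]ethyl]oxirane | C1O[C@@H]1CC[C@H]1CO1 | intermediate
4 | (2S)-4-[(2R)-oxiran-2-yl]butane-1,2-diol | C1O[C@@H]1CC[C@H](O)CO | intermediate
5 | [(2S,5S)-tetrahydrofuran-2,5-diyl]dimethanol | OC[C@@H]1CC[C@@H](CO)O1 | intermediate
6 | [(2S,5S)-5-(iodomethyl)tetrahydrofuran-2-yl]methanol | OC[C@@H]1CC[C@@H](CI)O1 | intermediate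
7 | methyl acrylate | C=CC(=O)OC | starting material
8 | methyl 4-[(2R,5S)-5-(hydroxymethyl)tetrahydrofuran-2-yl]butanoate | COC(=O)CCC[C@@H]1CC[C@@H](CO)O1 | intermediate
9 | methyl 4-[(2R,5S)-5-formyltetrahydrofuran-2-yl]butanoate | COC(=O)CCC[C@@H]1CC[C@@H](C=O)O1 | intermediate
10 | methyl 4-[(2R,5S)-5-ethynyltetrahydrofuran-2-yl]butanoate | COC(=O)CCC[C@@H]1CC[C@@H](C#C)O1 | intermediate
11 | hept-6-yn-1-ol | C#CCCCCCO | starting material
12 | 7-iodohept-1-yne | C#CCCCCCI | intermediate
13 | chlorobis(cyclopentadienyl)[(1E)-7-iodohept-1-en-1-yl]zirconium | Cl[Zr](/C=C/CCCCCI)(C1C=CC=C1)C1C=CC=C1 | intermediate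
14 | (1E)-1,7-diiodohept-1-ene | I/C=C/CCCCCI | intermediate
15 | [(6E)-7-iodohept-6-en-1-yl]triphenylphosphonium iodide | I/C=C/CCCCC[P+](c1ccccc1)(c1ccccc1)c1ccccc1.[I-] | intermediate
16 | 3,3-diethoxyprop-1-yne | CCOC(OCC)C#C | starting material
17 | chlorobis(cyclopentadienyl)[(1E)-3,3-diethoxyprop-1-en-1-yl]zirconium | CCOC(OCC)/C=C/[Zr](Cl)(C1C=CC=C1)C1C=CC=C1 | intermediate
18 | (1E)-1-bromo-3,3-diethoxyprop-1-ene | CCOC(OCC)/C=C/Br | intermediate
19 | (2E)-3-bromoprop-2-enal | O=C/C=C/Br | intermediate
20 | [(6E)-7-iodohept-6-en-1-ylidene]triphenylphosphorane | I/C=C/CCCCC=P(c1ccccc1)(c1ccccc1)c1ccccc1 | intermediate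
21 | (1E,3Z,9E)-1-bromo-10-iododeca-1,3,9-triene | Br/C=C/C=C\CCCC/C=C/I | intermediate
22 | methyl 4-[(2R,5S)-5-[(3E,9Z,11E)-12-bromododeca-3,9,11-trien-1-yn-1-yl]tetrahydrofuran-2-yl]butanoate | COC(=O)CCC[C@@H]1CC[C@@H](C#C/C=C/CCCC/C=C\C=C\Br)O1 | target

**Step count**

Total: 14 steps. Longest linear sequence: 8 steps (steps 1–7 and 14).

**Steps most likely to fail**

Step 3. The catalyst may not discriminate completely between the two enantiotopic oxiranes, or the second oxirane may be hydrolysed or opened in the 6-exo mode before the 5-exo closure; either lowers the enantiomeric purity or the yield of the diol. The fallback sets out from 3 and returns at 5 by racemic ring formation and classical resolution. Compound 3 is hydrolysed and cyclised without a chiral catalyst (dilute aqueous NaOH, hydroxide at the terminal carbon, alkoxide 5-exo closure with inversion) to rac-trans-(tetrahydrofuran-2,5-diyl)dimethanol F1. Esterification with (S)-2-methoxy-2-phenylacetic acid (DCC, DMAP, CH2Cl2, 0 °C) gives two diastereomeric diesters, [(2S,5S)-tetrahydrofuran-2,5-diyl]bis(methylene) bis[(2S)-2-methoxy-2-phenylacetate] F2 and its (2R,5R) diastereomer F3, which are separated by crystallisation or chromatography. Methanolysis of F2 (K2CO3, MeOH) releases 5.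

Step 13. The basic ylide may dehydrobrominate the β-bromoenal or add to its bromine-bearing carbon, and kinetic Z control may be incomplete. The fallback sets out from 15 and returns at 21, with bromine introduced only after the olefination. The ylide 20 from 15 is combined with (2E)-3-(tributylstannyl)prop-2-enal F4, obtained by MnO2 oxidation of (E)-3-(tributylstannyl)prop-2-en-1-ol, an established partner for Z-selective Wittig reactions. This should give tributyl[(1E,3Z,9E)-10-iododeca-1,3,9-trien-1-yl]stannane F5, and ipso bromodestannylation with NBS (MeCN, 0 °C), which proceeds with retention, gives 21.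

Step 14. Palladium may also insert into the dienyl C–Br bond of 21 or of the product, leading to double coupling or oligomers, and the alkyne may homocouple. The fallback sets out from 10 (with 11) and returns at 22, so that no C–Br bond is present during the palladium step. Hydrozirconation–iodinolysis of 11 with 2.2 equiv Cp2Zr(H)Cl (the first equivalent is consumed by the hydroxyl) gives (6E)-7-iodohept-6-en-1-ol F6. Sonogashira coupling of F6 with 10 gives methyl 4-[(2R,5S)-5-[(3E)-9-hydroxynon-3-en-1-yn-1-yl]tetrahydrofuran-2-yl]butanoate F7. Iodination (PPh3, I2, imidazole) gives methyl 4-[(2R,5S)-5-[(3E)-9-iodonon-3-en-1-yn-1-yl]tetrahydrofuran-2-yl]butanoate F8, and PPh3 in MeCN gives [(6E)-9-[(2S,5R)-5-(4-methoxy-4-oxobutyl)tetrahydrofuran-2-yl]non-6-en-8-yn-1-yl]triphenylphosphonium iodide F9. Deprotonation with NaN(SiMe3)2 at −78 °C and addition of 19 gives 22.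

**Further compounds**

F1 | step 3 | rac-trans-(tetrahydrofuran-2,5-diyl)dimethanol (both enantiomers) | OC[C@@H]1CC[C@@H](CO)O1.OC[C@H]1CC[C@H](CO)O1
F2 | step 3 | [(2S,5S)-tetrahydrofuran-2,5-diyl]bis(methylene) bis[(2S)-2-methoxy-2-phenylacetate] | CO[C@H](C(=O)OC[C@@H]1CC[C@@H](COC(=O)[C@@H](OC)c2ccccc2)O1)c1ccccc1
F3 | step 3 | [(2R,5R)-tetrahydrofuran-2,5-diyl]bis(methylene) bis[(2S)-2-methoxy-2-phenylacetate] | CO[C@H](C(=O)OC[C@H]1CC[C@H](COC(=O)[C@@H](OC)c2ccccc2)O1)c1ccccc1
F4 | step 13 | (2E)-3-(tributylstannyl)prop-2-enal | CCCC[Sn](CCCC)(CCCC)/C=C/C=O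
F5 | step 13 | tributyl[(1E,3Z,9E)-10-iododeca-1,3,9-trien-1-yl]stannane | CCCC[Sn](CCCC)(CCCC)/C=C/C=C\CCCC/C=C/I
F6 | step 14 | (6E)-7-iodohept-6-en-1-ol | OCCCCC/C=C/I
F7 | step 14 | methyl 4-[(2R,5S)-5-[(3E)-9-hydroxynon-3-en-1-yn-1-yl]tetrahydrofuran-2-yl]butanoate | COC(=O)CCC[C@@H]1CC[C@@H](C#C/C=C/CCCCCO)O1
F8 | step 14 | methyl 4-[(2R,5S)-5-[(3E)-9-iodonon-3-en-1-yn-1-yl]tetrahydrofuran-2-yl]butanoate | COC(=O)CCC[C@@H]1CC[C@@H](C#C/C=C/CCCCCI)O1
F9 | step 14 | [(6E)-9-[(2S,5R)-5-(4-methoxy-4-oxobutyl)tetrahydrofuran-2-yl]non-6-en-8-yn-1-yl]triphenylphosphonium iodide | COC(=O)CCC[C@@H]1CC[C@@H](C#C/C=C/CCCCC[P+](c2ccccc2)(c2ccccc2)c2ccccc2)O1.[I-]
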